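**Retrosynthetic overview**

1. The target is cut at the bond between pyridone C-3 and the carbinol carbon that becomes the ketone: decalin aldehyde 17 plus 3‑lithiated 2,4‑bis[2‑(trimethylsilyl)ethoxy]pyridine 28, which already carries the protected epoxy‑cyclohexanediol (from 5‑bromo‑2,4‑dichloropyridine 22 and enone 21 by aryllithium addition, then epoxidation anti to both silyloxy groups).
2. Decalin locants: C‑1 (propenyl), C‑2 (acyl), C‑3=C‑4 (methyl on C‑4), C‑4a, C‑7 (methyl), C‑8a. With the C‑4 methyl traced back to a ketone (via enol triflate), propenyl to formyl and acyl to ester, ring A is opened at C‑2–C‑3: intramolecular Michael addition of a methyl ketone (C‑3) to a 2‑substituted 4‑oxobut‑2‑enoate (C‑2).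
3. Enabling feature: in ring A, C‑3 lies between C‑4 (latent ketone) and C‑2, which is β to the carbon on C‑1 (latent formyl), so a 1,5‑dicarbonyl spans the C‑3–C‑2 bond. C‑1, C‑2 and C‑4a are then all α to a carbonyl, and the target decalin is the all‑equatorial trans isomer, so these three centres can be set under thermodynamic control.
4. Ring B with C‑8a, C‑4a and C‑7 comes from (S)‑citronellal 1 by Knoevenagel condensation and intramolecular ene reaction. The isopropenyl group formed there is the masked C‑4 acetyl, the malonate arm supplies C‑1 and its formyl carbon, and ethyl glyoxylate supplies C‑2 and the acyl carbon.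
5. Order of ring formation: ring B (ene, step 2), then ring A (Michael, step 7); the oxirane is made on the pyridine–cyclohexene fragment (step 19); pyridine and cyclohexane rings are bought in; fragments are joined in step 20.

Key step: step 7

Remark: the carbinol centre formed in step 20 is taken as an inconsequential epimer mixture (removed in step 21), and the sense of the transfer hydrogenation in step 13 is assigned by analogy with aryl ketones.

**Route**

Step 1
Reactants: 1 (S)-citronellal; 2 dimethyl malonate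
Product: 3 dimethyl 2-[(3S)-3,7-dimethyloct-6-en-1-ylidene]propanedioate
Conditions: piperidine (0.1 equiv), AcOH (0.1 equiv), CH2Cl2, rt
Reagents that add atoms: none
Why: Knoevenagel condensation of the aldehyde with the malonate; no stereocentre is formed and the methyl-bearing centre (future C-7) is untouched.

Step 2
Reactants: 3 dimethyl 2-[(3S)-3,7-dimethyloct-6-en-1-ylidene]propanedioate
Product: 4 dimethyl 2-[(1S,2S,5S)-5-methyl-2-(prop-1-en-2-yl)cyclohexyl]propanedioate
Conditions: FeCl3 on Al2O3 (cat.), CH2Cl2, −78 °C → rt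
Reagents that add atoms: none
Why: Lewis-acid-promoted intramolecular ene reaction of the alkylidene malonate through a chair-like transition state with the methyl group equatorial, which should set the future C-8a and C-4a trans-diequatorial relative to C-7 and unveil the isopropenyl group.

Step 3
Reactants: 4 dimethyl 2-[(1S,2S,5S)-5-methyl-2-(prop-1-en-2-yl)cyclohexyl]propanedioate
Product: 5 methyl 2-[(1R,2S,5S)-5-methyl-2-(prop-1-en-2-yl)cyclohexyl]acetate
Conditions: NaCl, H2O, DMSO, 160 °C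
Reagents that add atoms: none
Why: Krapcho dealkoxycarbonylation removes one ester of the malonate without touching a stereocentre.

Step 4
Reactants: 5 methyl 2-[(1R,2S,5S)-5-methyl-2-(prop-1-en-2-yl)cyclohexyl]acetate
Product: 6 2-[(1R,2S,5S)-5-methyl-2-(prop-1-en-2-yl)cyclohexyl]acetaldehyde
Conditions: i-Bu2AlH (1.1 equiv), CH2Cl2, −78 °C
Reagents that add atoms: none
Why: partial hydride reduction of the ester stops at the aldehyde because the aluminium hemiacetal is stable at low temperature.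

Step 5
Reactants: 6 2-[(1R,2S,5S)-5-methyl-2-(prop-1-en-2-yl)cyclohexyl]acetaldehyde; 7 ethyl glyoxylate
Product: 8 ethyl (2E)-3-[(1S,2S,5S)-5-methyl-2-(prop-1-en-2-yl)cyclohexyl]-4-oxobut-2-enoate
Conditions: Bu2NH (0.2 equiv), AcOH (0.2 equiv), toluene, 50 °C
Reagents that add atoms: none
Why: amine-salt-catalysed crossed aldol (Mannich-type) condensation between the enolisable aldehyde (its α-carbon becomes C-1) and the non-enolisable, highly electrophilic glyoxylate (its aldehyde carbon becomes C-2), the alkene geometry being of no consequence.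

Step 6
Reactants: 8 ethyl (2E)-3-[(1S,2S,5S)-5-methyl-2-(prop-1-en-2-yl)cyclohexyl]-4-oxobut-2-enoate
Product: 10 ethyl (2E)-3-[(1S,2S,5S)-2-acetyl-5-methylcyclohexyl]-4-oxobut-2-enoate, via ozonide 9 (not isolated)
Conditions: O3, CH2Cl2, −78 °C (Sudan Red 7B end-point); Me2S, −78 °C → rt
Reagents that add atoms: ozone, [O-][O+]=O
Why: ozonolysis should select the electron-rich 1,1-disubstituted alkene over the electron-poor enal–ester double bond, and reductive work-up gives the methyl ketone with the acetyl group still equatorial.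

Step 7
Reactants: 10 ethyl (2E)-3-[(1S,2S,5S)-2-acetyl-5-methylcyclohexyl]-4-oxobut-2-enoate
Product: 11 ethyl (1R,2R,4aS,7S,8aR)-1-formyl-7-methyl-4-oxodecahydronaphthalene-2-carboxylate
Conditions: pyrrolidine (0.2 equiv), AcOH (0.2 equiv), CH2Cl2, 0 °C → rt; then DBU (0.2 equiv), rt
Reagents that add atoms: none
Why: The pyrrolidine enamine of the methyl ketone (formed on the CH3 side, C-3) adds to C-2, the β-carbon of the iminium ion generated from the 4-oxobut-2-enoate, and hydrolysis returns the catalyst; the closest known type is the amine- or base-catalysed intramolecular Michael addition of a ketone to an enal giving a six-membered 1,5-dicarbonyl compound. Ring A closes in the 6-endo-trig mode through a chair-like transition state. C-2 is set in the C–C bond formation with the ester equatorial and can still be corrected by retro-Michael/Michael exchange, while C-1 (α to the formyl group) and C-4a (α to the ketone) equilibrate by enolisation under DBU, so the fixed centres C-8a and C-7 from step 2 should dictate the all-equatorial trans-decalin. The step needs 1,4- over 1,2-addition and attack at C-2 instead of five-ring closure at C-1: iminium activation makes C-2 the electrophilic β-carbon, C-2 is the unsubstituted terminus whereas C-1 is fully substituted, and aldol addition to the masked formyl group is reversible.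

Step 8
Reactants: 11 ethyl (1R,2R,4aS,7S,8aR)-1-formyl-7-methyl-4-oxodecahydronaphthalene-2-carboxylate
Product: 12 ethyl (1R,2R,4aS,7S,8aR)-7-methyl-4-oxo-1-[(1E)-prop-1-en-1-yl]decahydronaphthalene-2-carboxylate
Conditions: CrCl2 (8 equiv), CH3CHI2 (2 equiv), THF, rt
Reagents that add atoms: 1,1-diiodoethane, CC(I)I
Why: Takai–Utimoto ethylidenation is aldehyde-selective (ketone and ester untouched), non-basic (C-1 is not epimerised) and should give the (E)-propenyl group.

Step 9
Reactants: 12 ethyl (1R,2R,4aS,7S,8aR)-7-methyl-4-oxo-1-[(1E)-prop-1-en-1-yl]decahydronaphthalene-2-carboxylate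
Product: 14 ethyl (1R,2S,4aS,7S,8aR)-7-methyl-1-[(1E)-prop-1-en-1-yl]-4-{[(trifluoromethyl)sulfonyl]oxy}-1,2,4a,5,6,7,8,8a-octahydronaphthalene-2-carboxylate, via potassium enolate 13 (not isolated)
Conditions: KN(SiMe3)2 (1.05 equiv), THF, −78 °C; PhNTf2, −78 → 0 °C
Reagents that add atoms: N-phenylbis(trifluoromethanesulfonimide), O=S(=O)(N(c1ccccc1)S(=O)(=O)C(F)(F)F)C(F)(F)F (triflyl group of 14); potassium bis(trimethylsilyl)amide, C[Si](C)(C)[N-][Si](C)(C)C.[K+] (potassium of 13)
Why: kinetic deprotonation of the ketone at the less substituted C-3 methylene (C-4a is a hindered methine) followed by O-triflation fixes the alkene position at C-3=C-4 (regioselective enol triflate formation).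

Step 10
Reactants: 14 ethyl (1R,2S,4aS,7S,8aR)-7-methyl-1-[(1E)-prop-1-en-1-yl]-4-{[(trifluoromethyl)sulfonyl]oxy}-1,2,4a,5,6,7,8,8a-octahydronaphthalene-2-carboxylate
Product: 15 ethyl (1R,2S,4aS,7S,8aR)-4,7-dimethyl-1-[(1E)-prop-1-en-1-yl]-1,2,4a,5,6,7,8,8a-octahydronaphthalene-2-carboxylate
Conditions: MeMgBr (1.5 equiv), Fe(acac)3 (5 mol%), THF/NMP, −30 °C
Reagents that add atoms: methylmagnesium bromide, C[Mg]Br
Why: iron-catalysed cross-coupling of the alkenyl triflate with the methyl Grignard reagent installs the C-4 methyl group with retention of the double-bond position and tolerates the ester at low temperature.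

Step 11
Reactants: 15 ethyl (1R,2S,4aS,7S,8aR)-4,7-dimethyl-1-[(1E)-prop-1-en-1-yl]-1,2,4a,5,6,7,8,8a-octahydronaphthalene-2-carboxylate
Product: 16 [(1R,2S,4aS,7S,8aR)-4,7-dimethyl-1-[(1E)-prop-1-en-1-yl]-1,2,4a,5,6,7,8,8a-octahydronaphthalen-2-yl]methanol
Conditions: i-Bu2AlH (2.5 equiv), CH2Cl2, −78 → 0 °C
Reagents that add atoms: none
Why: hydride reduction of the ester to the primary alcohol leaves both alkenes and all stereocentres untouched.

Step 12
Reactants: 16 [(1R,2S,4aS,7S,8aR)-4,7-dimethyl-1-[(1E)-prop-1-en-1-yl]-1,2,4a,5,6,7,8,8a-octahydronaphthalen-2-yl]methanol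
Product: 17 (1R,2S,4aS,7S,8aR)-4,7-dimethyl-1-[(1E)-prop-1-en-1-yl]-1,2,4a,5,6,7,8,8a-octahydronaphthalene-2-carbaldehyde
Conditions: Dess–Martin periodinane, NaHCO3, CH2Cl2, 0 °C
Reagents that add atoms: none
Why: buffered Dess–Martin oxidation should give the β,γ-unsaturated aldehyde without epimerising C-2 or moving the double bond; the aldehyde is used at once.

Step 13
Reactants: 18 1,4-dioxaspiro[4.5]dec-6-en-8-one
Product: 19 (8R)-1,4-dioxaspiro[4.5]dec-6-en-8-ol
Conditions: RuCl(p-cymene)[(R,R)-TsDPEN] (1 mol%), HCO2Na, H2O/CH2Cl2, Bu4NCl (cat.), rt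
Reagents that add atoms: none
Why: asymmetric transfer hydrogenation of the enone carbonyl, in which the alkene takes the role of the aryl group in the usual model so that the (R,R)-ligand should give the (R)-allylic alcohol.

Step 14
Reactants: 19 (8R)-1,4-dioxaspiro[4.5]dec-6-en-8-ol
Product: 20 tert-butyl[(8R)-1,4-dioxaspiro[4.5]dec-6-en-8-yloxy]dimethylsilane
Conditions: TBSCl, imidazole, DMF, rt
Reagents that add atoms: tert-butyldimethylsilyl chloride, CC(C)(C)[Si](C)(C)Cl
Why: silylation of the secondary alcohol with retention of configuration.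

Step 15
Reactants: 20 tert-butyl[(8R)-1,4-dioxaspiro[4.5]dec-6-en-8-yloxy]dimethylsilane
Product: 21 (4R)-4-[(tert-butyldimethylsilyl)oxy]cyclohex-2-en-1-one
Conditions: PPTS (cat.), acetone/H2O, 50 °C
Reagents that add atoms: water, O
Why: mild acid-catalysed acetal hydrolysis unmasks the ketone in conjugation with the alkene and leaves the silyl ether and its stereocentre intact.

Step 16
Reactants: 22 5-bromo-2,4-dichloropyridine
Product: 23 5-bromo-2,4-bis[2-(trimethylsilyl)ethoxy]pyridine
Conditions: 2-(trimethylsilyl)ethanol (2.5 equiv), NaH (2.6 equiv), THF/DMF, 0 → 70 °C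
Reagents that add atoms: 2-(trimethylsilyl)ethanol, C[Si](C)(C)CCO
Why: double nucleophilic aromatic substitution of the 4- and 2-chlorides by the alkoxide, both activated by the ring nitrogen, while the 5-bromide is not displaced.

Step 17
Reactants: 23 5-bromo-2,4-bis[2-(trimethylsilyl)ethoxy]pyridine; 21 (4R)-4-[(tert-butyldimethylsilyl)oxy]cyclohex-2-en-1-one
Product: 25 (1S,4R)-1-{4,6-bis[2-(trimethylsilyl)ethoxy]pyridin-3-yl}-4-[(tert-butyldimethylsilyl)oxy]cyclohex-2-en-1-ol, via pyridin-3-yllithium 24 (not isolated)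
Conditions: n-BuLi (1.05 equiv), THF, −78 °C; then 21, −78 °C
Reagents that add atoms: n-butyllithium, [Li]CCCC (lithium of 24)
Why: bromine–lithium exchange and 1,2-addition of the aryllithium to the enone from the face opposite to the 4-silyloxy group should give the tertiary alcohol cis to the silyloxy group (new carbinol centre controlled by the existing C-4 centre).

Step 18
Reactants: 25 (1S,4R)-1-{4,6-bis[2-(trimethylsilyl)ethoxy]pyridin-3-yl}-4-[(tert-butyldimethylsilyl)oxy]cyclohex-2-en-1-ol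
Product: 26 5-[(1S,4R)-4-[(tert-butyldimethylsilyl)oxy]-1-[(triethylsilyl)oxy]cyclohex-2-en-1-yl]-2,4-bis[2-(trimethylsilyl)ethoxy]pyridine
Conditions: TESOTf, 2,6-lutidine, CH2Cl2, −78 → 0 °C
Reagents that add atoms: triethylsilyl trifluoromethanesulfonate, CC[Si](CC)(CC)OS(=O)(=O)C(F)(F)F
Why: silylation of the hindered tertiary alcohol with the silyl triflate removes the hydroxyl that would direct a peracid syn and protects it for the later lithiation.

Step 19
Reactants: 26 5-[(1S,4R)-4-[(tert-butyldimethylsilyl)oxy]-1-[(triethylsilyl)oxy]cyclohex-2-en-1-yl]-2,4-bis[2-(trimethylsilyl)ethoxy]pyridine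
Product: 27 5-[(1S,2R,5R,6R)-5-[(tert-butyldimethylsilyl)oxy]-2-[(triethylsilyl)oxy]-7-oxabicyclo[4.1.0]heptan-2-yl]-2,4-bis[2-(trimethylsilyl)ethoxy]pyridine
Conditions: mCPBA (1.5 equiv), NaHCO3, CH2Cl2, 0 °C → rt
Reagents that add atoms: 3-chloroperbenzoic acid, OOC(=O)c1cccc(Cl)c1
Why: Prilezhaev epoxidation in which, with both allylic oxygens silylated and on the same face, the peracid should attack the opposite face and so set both oxirane carbons trans to the two C–O bonds.

Step 20
Reactants: 27 5-[(1S,2R,5R,6R)-5-[(tert-butyldimethylsilyl)oxy]-2-[(triethylsilyl)oxy]-7-oxabicyclo[4.1.0]heptan-2-yl]-2,4-bis[2-(trimethylsilyl)ethoxy]pyridine; 17 (1R,2S,4aS,7S,8aR)-4,7-dimethyl-1-[(1E)-prop-1-en-1-yl]-1,2,4a,5,6,7,8,8a-octahydronaphthalene-2-carbaldehyde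
Product: 29 [(1R,2S,4aS,7S,8aR)-4,7-dimethyl-1-[(1E)-prop-1-en-1-yl]-1,2,4a,5,6,7,8,8a-octahydronaphthalen-2-yl]{5-[(1S,2R,5R,6R)-5-[(tert-butyldimethylsilyl)oxy]-2-[(triethylsilyl)oxy]-7-oxabicyclo[4.1.0]heptan-2-yl]-2,4-bis[2-(trimethylsilyl)ethoxy]pyridin-3-yl}methanol, via 3-lithiopyridine 28 (not isolated)
Conditions: n-BuLi (1.2 equiv), THF, −78 → −40 °C; then 17, −78 °C
Reagents that add atoms: n-butyllithium, [Li]CCCC (lithium of 28)
Why: directed ortho-lithiation at pyridine C-3 between the two alkoxy groups and 1,2-addition of the aryllithium to the aldehyde, which should outrun enolisation at −78 °C; the new carbinol centre is not controlled because it is oxidised next.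

Step 21
Reactants: 29 the carbinol from step 20
Product: 30 [(1R,2S,4aS,7S,8aR)-4,7-dimethyl-1-[(1E)-prop-1-en-1-yl]-1,2,4a,5,6,7,8,8a-octahydronaphthalen-2-yl]{5-[(1S,2R,5R,6R)-5-[(tert-butyldimethylsilyl)oxy]-2-[(triethylsilyl)oxy]-7-oxabicyclo[4.1.0]heptan-2-yl]-2,4-bis[2-(trimethylsilyl)ethoxy]pyridin-3-yl}methanone
Conditions: Dess–Martin periodinane, NaHCO3, CH2Cl2, rt
Reagents that add atoms: none
Why: buffered Dess–Martin oxidation of the secondary carbinol to the aryl ketone should neither move the β,γ-double bond nor epimerise C-2.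

Step 22
Reactants: 30 the ketone from step 21
Product: 31 4-hydroxy-5-[(1S,2R,5R,6S)-2,5-dihydroxy-7-oxabicyclo[4.1.0]heptan-2-yl]-3-{[(1R,2S,4aS,7S,8aR)-4,7-dimethyl-1-[(1E)-prop-1-en-1-yl]-1,2,4a,5,6,7,8,8a-octahydronaphthalen-2-yl]carbonyl}pyridin-2(1H)-one (CNP0494338.1)
Conditions: TBAF (8 equiv), AcOH (8 equiv), THF, 0 → 40 °C
Reagents that add atoms: none
Why: fluoride attacks silicon, so the two silyl ethers are cleaved and the two 2-(trimethylsilyl)ethyl ethers fragment to ethene and fluorotrimethylsilane to release the 4-hydroxy-2-pyridone, while acetic acid buffers the alkoxides so that the epoxide and C-2 should not be disturbed.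

**Compound list**

1 | (S)-citronellal, (3S)-3,7-dimethyloct-6-enal | O=CC[C@@H](C)CCC=C(C)C | starting material
2 | dimethyl malonate | COC(=O)CC(=O)OC | starting material
3 | dimethyl 2-[(3S)-3,7-dimethyloct-6-en-1-ylidene]propanedioate | COC(=O)C(=CC[C@@H](C)CCC=C(C)C)C(=O)OC | intermediate
4 | dimethyl 2-[(1S,2S,5S)-5-methyl-2-(prop-1-en-2-yl)cyclohexyl]propanedioate (all substituents equatorial) | COC(=O)C(C(=O)OC)[C@H]1C[C@@H](C)CC[C@@H]1C(C)=C | intermediate
5 | methyl 2-[(1R,2S,5S)-5-methyl-2-(prop-1-en-2-yl)cyclohexyl]acetate | COC(=O)C[C@H]1C[C@@H](C)CC[C@@H]1C(C)=C | intermediate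
6 | 2-[(1R,2S,5S)-5-methyl-2-(prop-1-en-2-yl)cyclohexyl]acetaldehyde | O=CC[C@H]1C[C@@H](C)CC[C@@H]1C(C)=C | intermediate
7 | ethyl glyoxylate (ethyl 2-oxoacetate) | CCOC(=O)C=O | starting material
8 | ethyl (2E)-3-[(1S,2S,5S)-5-methyl-2-(prop-1-en-2-yl)cyclohexyl]-4-oxobut-2-enoate | CCOC(=O)/C=C(/C=O)[C@H]1C[C@@H](C)CC[C@@H]1C(C)=C | intermediate
9 | ethyl (2E)-3-[(1S,2S,5S)-5-methyl-2-(3-methyl-1,2,4-trioxolan-3-yl)cyclohexyl]-4-oxobut-2-enoate (ozonide, trioxolane carbon undefined) | CCOC(=O)/C=C(/C=O)[C@H]1C[C@@H](C)CC[C@@H]1C2(C)OCOO2 | intermediate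
10 | ethyl (2E)-3-[(1S,2S,5S)-2-acetyl-5-methylcyclohexyl]-4-oxobut-2-enoate | CCOC(=O)/C=C(/C=O)[C@H]1C[C@@H](C)CC[C@@H]1C(C)=O | intermediate
11 | ethyl (1R,2R,4aS,7S,8aR)-1-formyl-7-methyl-4-oxodecahydronaphthalene-2-carboxylate (trans-fused, all substituents equatorial) | O=C[C@@H]1[C@H]2C[C@@H](C)CC[C@@H]2C(=O)C[C@H]1C(=O)OCC | intermediate
12 | ethyl (1R,2R,4aS,7S,8aR)-7-methyl-4-oxo-1-[(1E)-prop-1-en-1-yl]decahydronaphthalene-2-carboxylate | C/C=C/[C@@H]1[C@H]2C[C@@H](C)CC[C@@H]2C(=O)C[C@H]1C(=O)OCC | intermediate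
13 | potassium enolate of 12 (C-3=C-4 enolate) | C/C=C/[C@@H]1[C@H]2C[C@@H](C)CC[C@@H]2C([O-])=C[C@H]1C(=O)OCC.[K+] | intermediate
14 | ethyl (1R,2S,4aS,7S,8aR)-7-methyl-1-[(1E)-prop-1-en-1-yl]-4-{[(trifluoromethyl)sulfonyl]oxy}-1,2,4a,5,6,7,8,8a-octahydronaphthalene-2-carboxylate | C/C=C/[C@@H]1[C@H]2C[C@@H](C)CC[C@@H]2C(OS(=O)(=O)C(F)(F)F)=C[C@H]1C(=O)OCC | intermediate
15 | ethyl (1R,2S,4aS,7S,8aR)-4,7-dimethyl-1-[(1E)-prop-1-en-1-yl]-1,2,4a,5,6,7,8,8a-octahydronaphthalene-2-carboxylate | C/C=C/[C@@H]1[C@H]2C[C@@H](C)CC[C@@H]2C(C)=C[C@H]1C(=O)OCC | intermediate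
16 | [(1R,2S,4aS,7S,8aR)-4,7-dimethyl-1-[(1E)-prop-1-en-1-yl]-1,2,4a,5,6,7,8,8a-octahydronaphthalen-2-yl]methanol | C/C=C/[C@@H]1[C@H]2C[C@@H](C)CC[C@@H]2C(C)=C[C@H]1CO | intermediate
17 | (1R,2S,4aS,7S,8aR)-4,7-dimethyl-1-[(1E)-prop-1-en-1-yl]-1,2,4a,5,6,7,8,8a-octahydronaphthalene-2-carbaldehyde | C/C=C/[C@@H]1[C@H]2C[C@@H](C)CC[C@@H]2C(C)=C[C@H]1C=O | intermediate
18 | 1,4-dioxaspiro[4.5]dec-6-en-8-one | O=C1C=CC2(CC1)OCCO2 | starting material
19 | (8R)-1,4-dioxaspiro[4.5]dec-6-en-8-ol | O[C@H]1C=CC2(CC1)OCCO2 | intermediate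
20 | tert-butyl[(8R)-1,4-dioxaspiro[4.5]dec-6-en-8-yloxy]dimethylsilane | CC(C)(C)[Si](C)(C)O[C@H]1C=CC2(CC1)OCCO2 | intermediate
21 | (4R)-4-[(tert-butyldimethylsilyl)oxy]cyclohex-2-en-1-one | O=C1C=C[C@H](O[Si](C)(C)C(C)(C)C)CC1 | intermediate
22 | 5-bromo-2,4-dichloropyridine | Clc1cc(Cl)c(Br)cn1 | starting material
23 | 5-bromo-2,4-bis[2-(trimethylsilyl)ethoxy]pyridine | C[Si](C)(C)CCOc1cc(OCC[Si](C)(C)C)c(Br)cn1 | intermediate
24 | {4,6-bis[2-(trimethylsilyl)ethoxy]pyridin-3-yl}lithium | [Li]c1cnc(OCC[Si](C)(C)C)cc1OCC[Si](C)(C)C | intermediate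
25 | (1S,4R)-1-{4,6-bis[2-(trimethylsilyl)ethoxy]pyridin-3-yl}-4-[(tert-butyldimethylsilyl)oxy]cyclohex-2-en-1-ol (hydroxyl cis to the silyloxy group) | C[Si](C)(C)CCOc1cc(OCC[Si](C)(C)C)c(cn1)[C@]2(O)CC[C@@H](O[Si](C)(C)C(C)(C)C)C=C2 | intermediate
26 | 5-[(1S,4R)-4-[(tert-butyldimethylsilyl)oxy]-1-[(triethylsilyl)oxy]cyclohex-2-en-1-yl]-2,4-bis[2-(trimethylsilyl)ethoxy]pyridine | C[Si](C)(C)CCOc1cc(OCC[Si](C)(C)C)c(cn1)[C@]2(O[Si](CC)(CC)CC)CC[C@@H](O[Si](C)(C)C(C)(C)C)C=C2 | intermediate
27 | 5-[(1S,2R,5R,6R)-5-[(tert-butyldimethylsilyl)oxy]-2-[(triethylsilyl)oxy]-7-oxabicyclo[4.1.0]heptan-2-yl]-2,4-bis[2-(trimethylsilyl)ethoxy]pyridine (oxirane trans to both silyloxy groups) | C[Si](C)(C)CCOc1cc(OCC[Si](C)(C)C)c(cn1)[C@]2(O[Si](CC)(CC)CC)CC[C@@H](O[Si](C)(C)C(C)(C)C)[C@@H]3O[C@@H]32 | intermediate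
28 | 3-lithio derivative of 27 | C[Si](C)(C)CCOc1c([Li])c(OCC[Si](C)(C)C)c(cn1)[C@]2(O[Si](CC)(CC)CC)CC[C@@H](O[Si](C)(C)C(C)(C)C)[C@@H]3O[C@@H]32 | intermediate
29 | [(1R,2S,4aS,7S,8aR)-4,7-dimethyl-1-[(1E)-prop-1-en-1-yl]-1,2,4a,5,6,7,8,8a-octahydronaphthalen-2-yl]{5-[(1S,2R,5R,6R)-5-[(tert-butyldimethylsilyl)oxy]-2-[(triethylsilyl)oxy]-7-oxabicyclo[4.1.0]heptan-2-yl]-2,4-bis[2-(trimethylsilyl)ethoxy]pyridin-3-yl}methanol (carbinol epimers) | C/C=C/[C@@H]1[C@H]2C[C@@H](C)CC[C@@H]2C(C)=C[C@H]1C(O)c3c(OCC[Si](C)(C)C)c(cnc3OCC[Si](C)(C)C)[C@]4(O[Si](CC)(CC)CC)CC[C@@H](O[Si](C)(C)C(C)(C)C)[C@@H]5O[C@@H]54 | intermediate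
30 | the corresponding methanone (aryl ketone of 29) | C/C=C/[C@@H]1[C@H]2C[C@@H](C)CC[C@@H]2C(C)=C[C@H]1C(=O)c3c(OCC[Si](C)(C)C)c(cnc3OCC[Si](C)(C)C)[C@]4(O[Si](CC)(CC)CC)CC[C@@H](O[Si](C)(C)C(C)(C)C)[C@@H]5O[C@@H]54 | intermediate
31 | 4-hydroxy-5-[(1S,2R,5R,6S)-2,5-dihydroxy-7-oxabicyclo[4.1.0]heptan-2-yl]-3-{[(1R,2S,4aS,7S,8aR)-4,7-dimethyl-1-[(1E)-prop-1-en-1-yl]-1,2,4a,5,6,7,8,8a-octahydronaphthalen-2-yl]carbonyl}pyridin-2(1H)-one | C/C=C/[C@@H]1[C@H]2C[C@@H](C)CC[C@@H]2C(C)=C[C@H]1C(=O)c1c(O)c([C@]2(O)CC[C@@H](O)[C@@H]3O[C@@H]32)c[nH]c1=O | target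

**Summary**

Total step count: 22.
Longest linear sequence: 15 steps (steps 1–12, then 20–22, from (S)-citronellal).

Steps most likely to fail:

- **Step 7 (key step).** The ketone-derived nucleophile may add 1,2 to the formyl carbon (intramolecular aldol followed by irreversible dehydration), or close a five-membered ring at C-1, instead of the six-ring Michael closure at C-2. Fallback: set out from 8 (before ozonolysis) and close ring A on the alkene instead of on the ketone. With Me2AlCl (1.1 equiv, CH2Cl2, −78 → 0 °C) the terminal carbon of the isopropenyl group should attack C-2 of the Lewis-acid-bound enal (cation–olefin/ene closure, 6-endo), with transfer of a methyl hydrogen to C-1. This would give the exocyclic-methylene aldehyde ester F1. Ozonolysis of the methylidene group of F1 (O3, then Me2S), followed by the DBU equilibration of step 7, returns to the route at 11.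

- **Step 19.** Oxidation at the pyridine nitrogen may compete with the sluggish, doubly allylic-oxygenated alkene, and facial discrimination may be insufficient. Fallback: set out from 26 and deliver the oxygen by osmylation instead of a peracid. OsO4 (cat.)/NMO in acetone–water should dihydroxylate from the face opposite to the two allylic silyloxy groups and does not touch the pyridine nitrogen, giving the cis-diol F2. Conversion into the cyclic orthoacetate (MeC(OMe)3, PPTS) and opening with AcBr should give the trans-acetoxy bromide F3. K2CO3 in MeOH then closes the oxirane with a second inversion at the same carbon, so the oxirane ends up on the face of the diol, returning to the route at 27.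

- **Step 22.** During the prolonged fluoride treatment needed for the 2-O-(trimethylsilyl)ethyl group, the β,γ-double bond may migrate into conjugation with the ketone or C-2 may epimerise. Fallback: set out from 29 and reverse the order of deprotection and oxidation. TBAF/AcOH in THF on the carbinol, where no enolisable ketone is present, should give the fully deprotected carbinol F4. Activated MnO2 in CH2Cl2 should then oxidise only the pyridone-activated (benzylic-type) carbinol, leaving the saturated secondary alcohol of the cyclohexane, and returns to the route at 31.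

Further compounds
F1 | step 7 | 4-methylidene analogue of 11: ethyl 1-formyl-7-methyl-4-methylidenedecahydronaphthalene-2-carboxylate, same configuration as 11 | O=C[C@@H]1[C@H]2C[C@@H](C)CC[C@@H]2C(=C)C[C@H]1C(=O)OCC
F2 | step 19 | cis-diol of 26 (both new hydroxyls trans to the two silyloxy groups) | C[Si](C)(C)CCOc1cc(OCC[Si](C)(C)C)c(cn1)[C@]2(O[Si](CC)(CC)CC)CC[C@@H](O[Si](C)(C)C(C)(C)C)[C@H](O)[C@@H]2O
F3 | step 19 | trans-acetoxy bromide from F2 (bromide next to the silyloxy-bearing CH, acetate next to the quaternary carbon) | C[Si](C)(C)CCOc1cc(OCC[Si](C)(C)C)c(cn1)[C@]2(O[Si](CC)(CC)CC)CC[C@@H](O[Si](C)(C)C(C)(C)C)[C@@H](Br)[C@@H]2OC(C)=O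
F4 | step 22 | fully deprotected carbinol: the secondary alcohol corresponding to 31 (carbinol epimers) | C/C=C/[C@@H]1[C@H]2C[C@@H](C)CC[C@@H]2C(C)=C[C@H]1C(O)c1c(O)c([C@]2(O)CC[C@@H](O)[C@@H]3O[C@@H]32)c[nH]c1=O
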